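Readings and results were generated by integration with made-up constants, and the scatter is random.

| setting | ash | oak | alder | flask |
|---|---|---|---|---|
| Q | 0.10 M | 0.10 M | 0.15 M | 0.10 M |
| G | 0.34 M | 0.75 M | 0.50 M | 0.500 M |
| remark | run made earlier | run made earlier | run made earlier |  |
| time |  |  |  | 3.0 min |

| run | time / s | E / % | Q / % | Z / % |
|---|---|---|---|---|
| ash | 15.0 | 20.7 | 49.9 | 29.1 |
| ash | 30.0 | 33.5 | 40.0 | 26.2 |
| ash | 50.0 | 45.4 | 33.0 | 22.0 |
| ash | 60.0 | 49.2 | 29.4 | 19.6 |
| ash | 80.0 | 57.0 | 25.7 | 16.8 |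
| ash | 90.0 | 59.9 | 24.7 | 15.8 |
| ash | 120 | 66.6 | 20.2 | 13.0 |
| oak | 15.0 | 39.4 | 35.5 | 23.2 |
| oak | 30.0 | 58.4 | 23.6 | 17.9 |
| oak | 50.0 | 72.7 | 15.0 | 11.8 |
| oak | 60.0 | 77.9 | 12.9 | 9.5 |
| oak | 80.0 | 83.8 | 8.9 | 5.6 |
| oak | 90.0 | 86.8 | 8.7 | 5.1 |
| oak | 120 | 91.4 | 4.6 | 3.5 |
| alder | 10.0 | 21.7 | 51.9 | 26.3 |
| alder | 15.0 | 28.6 | 43.7 | 27.2 |
| alder | 30.0 | 44.0 | 32.7 | 22.6 |
| alder | 60.0 | 61.4 | 22.7 | 15.3 |
| alder | 120 | 77.7 | 13.4 | 8.4 |

(readings scatter by 0.3 percentage points)



- concentration of E at 3.0 min, in M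
- concentration of Q at 3.0 min, in M
- concentration of Z at 3.0 min, in M

You are handed no rate constants, so take a constant from the readings: late in the ash and alder runs, at 120 s, [Z]/[Q] reads 0.637. The ash readings of E, Q and Z then add to 99.8% of the charge, so I treat what has not become E as a pool of Q and Z in pre-equilibrium. Follow one molecule in that pool: it passes back and forth between the two forms, and its chance of standing as Q at a given moment is the Q share of the pool, 0.611. So [Q] is that share of the charge of Q minus [E], and [Z] is the remainder.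

Now turn the question round. For more Z than Q in the pool, the ratio would have to pass 1. Yet the oak run, charged with more G than ash or alder, reads 0.758 at 30.0 s. The flask has less G than oak, 0.500 M, so I expect Q to stay the larger form at 3.0 min, in the ratio above.

The forecast, holding that “Q and Z equilibrate quickly”, puts the ratio near 0.65 against my 0.637. It gives [E] = 0.0885 M (0.085 M to 0.092 M), [Q] = 0.007 M (0.005 M to 0.009 M) and [Z] = 0.0045 M (0.003 M to 0.0062 M).

The flask gives [E] = 0.0871 M, [Q] = 0.00787 M and [Z] = 0.00502 M, each inside the forecast's range. The equations behind it are these: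

    Q + G → L + X (k = 0.0680 /M/s)
    Q ⇌ Z (K = 0.600, k = 0.0620 /s)
    L → E (k = 1.30 /s)
    G → J (k = 0.00560 /s)

In this flask the share, applied to the 0.0129 M not yet E, gives [Q] = 0.00791 M against the 0.00787 M found. Charged with 0.060 M of Q, at the same G and time, a neighbour flask reaches [E] = 0.0531 M, which leaves 0.00690 M not yet E. The share makes 0.00422 M of that Q, and that neighbour holds [Q] = 0.00416 M.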